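In ring B, C2' to C5' each bear an oxygen, C6' bears hydrogen and C1' bears the chromone. These six carbons are assembled from a squarate ester, which supplies C2'–C5' with their oxygens, and a vinyl unit, which supplies C6' and C1' and carries the masked formyl carbon that becomes C2 of ring C. The precursor is cyclobutenone 5: diisopropyl squarate with a hydroxyl and an E-3,3-diethoxypropenyl group on one former carbonyl carbon. Heating 5 opens the four-membered ring to a dienylketene that closes to hydroquinone 8, forming the C1'–C2' bond and the whole of ring B in one operation. Aldehyde 13, made from 8, is joined to protected phloroacetophenone by aldol condensation and oxidative cyclisation.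

Key step: step 3

Remark: the target is achiral, so the only stereochemical elements to control are the E alkenes of 2, 5 and 16; the carbinol centre of 5 is racemic and disappears in step 3.

Step 1
Reactants: 1 3,3-diethoxyprop-1-yne
Product: 2 tributyl[(E)-3,3-diethoxyprop-1-enyl]stannane
Conditions: Bu3SnH (1.1 equiv), AIBN (cat.), neat, 85 °C; distil
Reagents that add atoms: tributyltin hydride, CCCC[SnH](CCCC)CCCC
Why: Radical hydrostannylation of a terminal alkyne puts tin on the unsubstituted carbon, and because addition of the tin radical is reversible at this temperature the first-formed Z adduct should equilibrate to the more stable E vinylstannane, while the acetal is inert to radicals.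

Step 2
Reactants: 2 tributyl[(E)-3,3-diethoxyprop-1-enyl]stannane; 3 diisopropyl squarate
Product: 5 racemic 4-[(E)-3,3-diethoxyprop-1-enyl]-4-hydroxy-2,3-di(propan-2-yloxy)cyclobut-2-en-1-one, via vinyllithium 4 (not isolated)
Conditions: n-BuLi, THF, −78 °C; cannulate into 3 in THF, −78 °C; aq. NH4Cl at −78 °C
Reagents that add atoms: none
Why: Tin–lithium exchange keeps the E geometry, and the vinyllithium adds 1,2 to one of the two equivalent squarate carbonyls, after which the remaining carbonyl is a deactivated vinylogous ester next to a lithium alkoxide and should resist a second addition at −78 °C; the carbinol carbon forms racemic and is erased in step 3.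

Step 3
Reactants: 5 racemic 4-[(E)-3,3-diethoxyprop-1-enyl]-4-hydroxy-2,3-di(propan-2-yloxy)cyclobut-2-en-1-one
Product: 8 2-(diethoxymethyl)-5,6-di(propan-2-yloxy)benzene-1,4-diol, via dienylketene 6 (not isolated), via cyclohexadienone 7 (not isolated)
Conditions: degassed toluene (dilute), 110 °C, Ar, base-washed glassware; concentrate under Ar and use crude at once
Reagents that add atoms: none
Why: Thermal conrotatory four-electron opening of the cyclobutenone breaks the bond between the carbonyl carbon and the carbinol carbon and gives dienylketene 6; the hydroxyl rotates outward, as donor substituents do, which leaves the alkenyl group on the inside, next to the ketene. A six-electron disrotatory electrocyclisation then joins the ketene carbon to the acetal-bearing alkene terminus (the C2'–C1' bond), closing the six-membered carbocycle as cyclohexadienone 7, which enolises to the aromatic hydroquinone 8. This is the Moore rearrangement of squarate-derived 4-alkenyl-4-hydroxycyclobutenones, a directly applicable reaction class. No stereocentre results, because the carbinol centre of 5 becomes trigonal and the transient tetrahedral carbon of 7 is lost on tautomerisation. The step needs the torquoselective outward rotation of the hydroxyl, so that the ketene cyclises onto carbon instead of being captured by the hydroxyl as a furanone, and this is secured by the donor character of that oxygen; the E alkene keeps the acetal on the outside of the closing triene. Neutral, oxygen-free conditions should preserve the acetal and the electron-rich hydroquinone.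

Step 4
Reactants: 8 2-(diethoxymethyl)-5,6-di(propan-2-yloxy)benzene-1,4-diol
Product: 10 2,5-dimethoxy-3,4-di(propan-2-yloxy)benzaldehyde, via acetal 9 (not isolated)
Conditions: MeI (excess), K2CO3, acetone, reflux, Ar; filter, concentrate; then 1 M HCl (cat.), THF, rt
Reagents that add atoms: iodomethane, CI; water, O
Why: Williamson ether synthesis caps both phenols before air can oxidise the hydroquinone, and brief aqueous acid then hydrolyses the diethyl acetal to the aldehyde without affecting aryl methyl or isopropyl ethers.

Step 5
Reactants: 10 2,5-dimethoxy-3,4-di(propan-2-yloxy)benzaldehyde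
Product: 11 3,4-dihydroxy-2,5-dimethoxybenzaldehyde
Conditions: BCl3 (1 M in CH2Cl2, 3 equiv), CH2Cl2, −78 → 0 °C, short reaction time; then H2O
Reagents that add atoms: none
Why: Lewis-acid dealkylation of aryl isopropyl ethers, in which the boron-complexed secondary ether ionises readily to 2-chloropropane whereas a methyl ether needs the slower displacement at methyl, so at or below 0 °C both isopropyl groups should leave while the two methoxy groups, including the one beside the formyl group, remain; water then hydrolyses the aryl borate to the catechol.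

Step 6
Reactants: 11 3,4-dihydroxy-2,5-dimethoxybenzaldehyde
Product: 12 3-hydroxy-2,4,5-trimethoxybenzaldehyde
Conditions: MeI (1.05 equiv), Li2CO3, DMF, 45 °C
Reagents that add atoms: iodomethane, CI
Why: Regioselective Williamson methylation, in which the hydroxyl para to the formyl group is the more acidic because its phenoxide is conjugated with the carbonyl, so the weak base Li2CO3 should ionise essentially only O4, as is known for 3,4-dihydroxybenzaldehydes.

Step 7
Reactants: 12 3-hydroxy-2,4,5-trimethoxybenzaldehyde
Product: 13 3-(benzyloxy)-2,4,5-trimethoxybenzaldehyde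
Conditions: BnBr, K2CO3, DMF, rt
Reagents that add atoms: benzyl bromide, BrCc1ccccc1
Why: Williamson benzylation of the remaining phenol installs a group that tolerates the basic aldol and the iodine step and leaves by hydrogenolysis at the end.

Step 8
Reactants: 14 2',4',6'-trihydroxyacetophenone
Product: 15 1-[2,4-bis(benzyloxy)-6-hydroxyphenyl]ethan-1-one
Conditions: BnBr (2.0 equiv), K2CO3, DMF, rt
Reagents that add atoms: benzyl bromide, BrCc1ccccc1
Why: Williamson benzylation with two equivalents alkylates the para hydroxyl and one ortho hydroxyl, whereas the last ortho hydroxyl is held in a hydrogen bond to the ketone and stays free for the later ring closure.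

Step 9
Reactants: 13 3-(benzyloxy)-2,4,5-trimethoxybenzaldehyde; 15 1-[2,4-bis(benzyloxy)-6-hydroxyphenyl]ethan-1-one
Product: 16 (E)-1-[2,4-bis(benzyloxy)-6-hydroxyphenyl]-3-[3-(benzyloxy)-2,4,5-trimethoxyphenyl]prop-2-en-1-one
Conditions: KOH, EtOH/THF, rt
Reagents that add atoms: none
Why: Claisen–Schmidt condensation of the methyl ketone enolate with a non-enolisable aldehyde, the dehydration giving the conjugated E enone under thermodynamic control.

Step 10
Reactants: 16 (E)-1-[2,4-bis(benzyloxy)-6-hydroxyphenyl]-3-[3-(benzyloxy)-2,4,5-trimethoxyphenyl]prop-2-en-1-one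
Product: 18 5,7-bis(benzyloxy)-2-[3-(benzyloxy)-2,4,5-trimethoxyphenyl]-4H-chromen-4-one, via flavanone 17 (not isolated)
Conditions: I2 (cat.), DMSO, 130 °C
Reagents that add atoms: none
Why: Oxidative cyclisation of a 2'-hydroxychalcone, in which oxa-Michael closure of the free phenol onto the enone gives flavanone 17 and iodine dehydrogenates it to the flavone while DMSO acts as terminal oxidant and regenerates iodine; any partial loss of the benzyl group on O5 would be harmless because step 11 removes all of them.

Step 11
Reactants: 18 5,7-bis(benzyloxy)-2-[3-(benzyloxy)-2,4,5-trimethoxyphenyl]-4H-chromen-4-one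
Product: 19 5,7,3'-trihydroxy-2',4',5'-trimethoxyflavone
Conditions: H2 (1 atm), Pd/C (10% palladium on carbon), THF/MeOH, rt
Reagents that add atoms: none
Why: Catalytic hydrogenolysis cleaves the three benzyl ethers, while aryl methyl ethers are inert and the chromone double bond, part of a vinylogous ester, should not be reduced at one atmosphere and room temperature.

Compound list
1 | 3,3-diethoxyprop-1-yne | C#CC(OCC)OCC | starting material
2 | tributyl[(E)-3,3-diethoxyprop-1-enyl]stannane | CCCC[Sn](CCCC)(CCCC)/C=C/C(OCC)OCC | intermediate
3 | diisopropyl squarate (3,4-di(propan-2-yloxy)cyclobut-3-ene-1,2-dione) | CC(C)OC1=C(OC(C)C)C(=O)C1=O | starting material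
4 | [(E)-3,3-diethoxyprop-1-enyl]lithium | [Li]/C=C/C(OCC)OCC | intermediate (not isolated)
5 | racemic 4-[(E)-3,3-diethoxyprop-1-enyl]-4-hydroxy-2,3-di(propan-2-yloxy)cyclobut-2-en-1-one | CCOC(OCC)/C=C/C1(O)C(OC(C)C)=C(OC(C)C)C1=O | intermediate
6 | (3Z,5E)-7,7-diethoxy-4-hydroxy-2,3-di(propan-2-yloxy)hepta-1,3,5-trien-1-one (dienylketene) | O=C=C(OC(C)C)/C(OC(C)C)=C(O)\C=C\C(OCC)OCC | intermediate (not isolated)
7 | racemic 6-(diethoxymethyl)-4-hydroxy-2,3-di(propan-2-yloxy)cyclohexa-2,4-dien-1-one | CCOC(OCC)C1C=C(O)C(OC(C)C)=C(OC(C)C)C1=O | intermediate (not isolated)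
8 | 2-(diethoxymethyl)-5,6-di(propan-2-yloxy)benzene-1,4-diol | CCOC(OCC)c1cc(O)c(OC(C)C)c(OC(C)C)c1O | intermediate
9 | 1-(diethoxymethyl)-2,5-dimethoxy-3,4-di(propan-2-yloxy)benzene | CCOC(OCC)c1cc(OC)c(OC(C)C)c(OC(C)C)c1OC | intermediate (not isolated)
10 | 2,5-dimethoxy-3,4-di(propan-2-yloxy)benzaldehyde | O=Cc1cc(OC)c(OC(C)C)c(OC(C)C)c1OC | intermediate
11 | 3,4-dihydroxy-2,5-dimethoxybenzaldehyde | O=Cc1cc(OC)c(O)c(O)c1OC | intermediate
12 | 3-hydroxy-2,4,5-trimethoxybenzaldehyde | O=Cc1cc(OC)c(OC)c(O)c1OC | intermediate
13 | 3-(benzyloxy)-2,4,5-trimethoxybenzaldehyde | O=Cc1cc(OC)c(OC)c(OCc2ccccc2)c1OC | intermediate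
14 | 2',4',6'-trihydroxyacetophenone | CC(=O)c1c(O)cc(O)cc1O | starting material
15 | 1-[2,4-bis(benzyloxy)-6-hydroxyphenyl]ethan-1-one | CC(=O)c1c(O)cc(OCc2ccccc2)cc1OCc1ccccc1 | intermediate
16 | (E)-1-[2,4-bis(benzyloxy)-6-hydroxyphenyl]-3-[3-(benzyloxy)-2,4,5-trimethoxyphenyl]prop-2-en-1-one | O=C(/C=C/c1cc(OC)c(OC)c(OCc2ccccc2)c1OC)c1c(O)cc(OCc2ccccc2)cc1OCc1ccccc1 | intermediate
17 | racemic 5,7-bis(benzyloxy)-2-[3-(benzyloxy)-2,4,5-trimethoxyphenyl]chroman-4-one | COc1cc(C2CC(=O)c3c(OCc4ccccc4)cc(OCc4ccccc4)cc3O2)c(OC)c(OCc2ccccc2)c1OC | intermediate (not isolated)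
18 | 5,7-bis(benzyloxy)-2-[3-(benzyloxy)-2,4,5-trimethoxyphenyl]-4H-chromen-4-one | COc1cc(-c2cc(=O)c3c(OCc4ccccc4)cc(OCc4ccccc4)cc3o2)c(OC)c(OCc2ccccc2)c1OC | intermediate
19 | 5,7,3'-trihydroxy-2',4',5'-trimethoxyflavone (5,7-dihydroxy-2-(3-hydroxy-2,4,5-trimethoxyphenyl)-4H-chromen-4-one) | COc1cc(-c2cc(=O)c3c(O)cc(O)cc3o2)c(OC)c(O)c1OC | target

Total step count: 11
Longest linear sequence: 10 steps (steps 1–7, then 9, 10 and 11); step 8 is a one-step branch.

Steps most likely to fail

Step 3 (key step). Three processes threaten it: oxidation of the electron-rich hydroquinone by traces of air during concentration; capture of the ketene by the free tertiary hydroxyl (lactonisation) if ring opening is not fully torquoselective; and thermal loss of ethanol from the acetal next to the new phenol. The fallback sets out from 5 and caps the carbinol oxygen before heating. Methylation (MeI, Ag2O, K2CO3, MeCN, rt) should give racemic 4-[(E)-3,3-diethoxyprop-1-enyl]-4-methoxy-2,3-di(propan-2-yloxy)cyclobut-2-en-1-one F1. Thermolysis of this ether (degassed toluene or p-xylene, reflux) follows the same ring opening and six-electron closure but should end at the monomethyl ether 6-(diethoxymethyl)-4-methoxy-2,3-di(propan-2-yloxy)phenol F2. F2 cannot be oxidised to a quinone, and its precursor has no hydroxyl to trap the ketene. Methylation of the remaining phenol (MeI, K2CO3, acetone) comes back to the route at 9, which is hydrolysed to 10 as in step 4.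

Step 5. Chelation of boron between the formyl oxygen and the neighbouring methoxy group may cause demethylation that competes with the slower cleavage of the isopropyl ether para to the aldehyde. The fallback sets out from 2 and replaces Lewis-acid dealkylation by hydrogenolysis:
- Squaric acid is esterified with benzyl alcohol (toluene, azeotropic removal of water) to 3,4-bis(benzyloxy)cyclobut-3-ene-1,2-dione F3.
- Vinyllithium 4, generated from 2 as in step 2, adds to it to give racemic 2,3-bis(benzyloxy)-4-[(E)-3,3-diethoxyprop-1-enyl]-4-hydroxycyclobut-2-en-1-one F4.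
- Thermolysis as in step 3 should give 5,6-bis(benzyloxy)-2-(diethoxymethyl)benzene-1,4-diol F5.
- Methylation (MeI, K2CO3, acetone, no acid stage) gives 3,4-bis(benzyloxy)-1-(diethoxymethyl)-2,5-dimethoxybenzene F6.
- Hydrogenolysis (H2, Pd/C, EtOAc, trace Et3N) gives 4-(diethoxymethyl)-3,6-dimethoxybenzene-1,2-diol F7.
- Dilute HCl in aqueous THF hydrolyses the acetal and comes back to the route at 11.

Step 6. The two catechol oxygens may be incompletely discriminated, leading to alkylation at the wrong oxygen or at both. The fallback sets out from 11 and uses the regiochemistry of nucleophilic aromatic substitution instead of phenoxide acidity. The catechol is bridged (CH2Br2, Cs2CO3, DMF, 100 °C) to 4,7-dimethoxy-1,3-benzodioxole-5-carbaldehyde F8. NaOMe in MeOH/DMSO at 120–150 °C should then open the dioxole by attack of methoxide at the ring carbon para to the formyl group. The displaced oxygen stays on the neighbouring carbon and sheds formaldehyde, so the methoxy group lands on C4 and the free hydroxyl on C3. This comes back to the route at 12.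

Further compounds
F1 | step 3 | racemic 4-[(E)-3,3-diethoxyprop-1-enyl]-4-methoxy-2,3-di(propan-2-yloxy)cyclobut-2-en-1-one | CCOC(OCC)/C=C/C1(OC)C(OC(C)C)=C(OC(C)C)C1=O
F2 | step 3 | 6-(diethoxymethyl)-4-methoxy-2,3-di(propan-2-yloxy)phenol | CCOC(OCC)c1cc(OC)c(OC(C)C)c(OC(C)C)c1O
F3 | step 5 | 3,4-bis(benzyloxy)cyclobut-3-ene-1,2-dione | O=C1C(=O)C(OCc2ccccc2)=C1OCc1ccccc1
F4 | step 5 | racemic 2,3-bis(benzyloxy)-4-[(E)-3,3-diethoxyprop-1-enyl]-4-hydroxycyclobut-2-en-1-one | CCOC(OCC)/C=C/C1(O)C(OCc2ccccc2)=C(OCc2ccccc2)C1=O
F5 | step 5 | 5,6-bis(benzyloxy)-2-(diethoxymethyl)benzene-1,4-diol | CCOC(OCC)c1cc(O)c(OCc2ccccc2)c(OCc2ccccc2)c1O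
F6 | step 5 | 3,4-bis(benzyloxy)-1-(diethoxymethyl)-2,5-dimethoxybenzene | CCOC(OCC)c1cc(OC)c(OCc2ccccc2)c(OCc2ccccc2)c1OC
F7 | step 5 | 4-(diethoxymethyl)-3,6-dimethoxybenzene-1,2-diol | CCOC(OCC)c1cc(OC)c(O)c(O)c1OC
F8 | step 6 | 4,7-dimethoxy-1,3-benzodioxole-5-carbaldehyde | O=Cc1cc(OC)c2OCOc2c1OC
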